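## The problem

Epimedonin L 17 is a flavone with no stereocentre: rings A and C form a 5,7-dihydroxychromen-4-one carrying a prenyl group on C8, and ring B is a 4'-hydroxyphenyl group on C2 with prenyl groups on both C3' and C5'. Since every alkene ends in a gem-dimethyl carbon, the task is purely constitutional: where the three prenyl groups sit, and how they survive. Each prenyl group is a trisubstituted alkene ortho to a phenolic oxygen, which rules out strong Brønsted or Lewis acids (chroman formation), electrophilic halogen, strong oxidants and hydrogenation, and with them benzyl ethers and the hot H2SO4/AcOH normally used to close flavones. Ring B is the harder half, because placing two prenyl groups ortho to a para-substituted phenol by alkylation meets O- versus C-alkylation and mono- versus di-alkylation. Ring A poses the 8- versus 6-prenyl question, which is decided by which of the two oxygens ortho to the acyl group becomes O1; the other must stay masked until ring C is closed, because a free choice, or Wessely–Moser equilibration under acid, would deliver the 6-prenyl isomer. The feature that opens ring B to construction is its local symmetry: C4' carries the hydroxyl, its neighbours C3' and C5' each carry a prenyl CH2, and the only other substituent sits on C1'. Read as a ketone, C4' with its two α-carbons is 2,10-dimethylundeca-2,9-dien-6-one 5, and C2'–C1'–C6' is a malonaldehyde whose C1' substituent can be the ester that later becomes C2 of the flavone.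

## Retrosynthesis

**17 from 16 (three O–allyl bonds).** The last operation should be neutral, because the free target has three ortho-prenylphenols. The three phenols are therefore masked as allyl ethers in 16 and released by zerovalent palladium. Acetal protecting groups would need acid at the end, and benzyl ethers would need hydrogen or a Lewis acid. The forward step must tell O-allyl from C-prenyl; the C-prenyl groups have no leaving group and cannot ionize.

**16 from 15 (O1–C2 bond, loss of water).** Ring C is opened to the 1,3-diketone 15. In 15 only one phenolic oxygen is free, the one next to the prenyl-bearing carbon of ring A, so only it can become O1 and the 8-prenyl pattern is fixed. This holds only if the other ortho oxygen stays an ether through the acid-catalysed ring closure. An allyl ether does; an acid-labile group might not.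

**15 from 14 and 11 (C2–C3 bond).** The diketone is cut between the acetyl methyl carbon of ketone 14 and the ester carbonyl of benzoate 11, a crossed Claisen condensation. Making the same bond by O-aroylation and acyl migration would add a saponification and an esterification. A chalcone route would need an aldehyde and an oxidative cyclization hostile to prenyl groups. The chosen cut divides 15 into two halves of similar size and uses the ester function of 11 as it stands.

**14 from 13, and 13 from 12 and 2.** The two allyl ethers of 14 are removed to give the triol 13, and the C3–CH2 bond of 13 is cut to give 2,4,6-trihydroxyacetophenone 12 and prenyl bromide 2. The two ring CH positions of 12 are equivalent, so mono-C-prenylation gives one constitution. The forward allylation must leave the hydroxyl between the acetyl and the prenyl group free.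

**11 from 10, and 10 from 5 and 8 by way of 9 (C2'–C3' and C5'–C6' bonds; the key cut).** Removing the allyl ether of 11 gives ethyl 4-hydroxy-3,5-diprenylbenzoate 10. Cutting the two aryl–CH2 bonds of 10 would lead back to prenylation of a 4-hydroxybenzoate, with the O/C and mono/di problems. Ring B itself is cut instead, between C2' and C3' and between C5' and C6'. This gives the symmetric ketone 5 and ethyl 2-formyl-3-oxopropanoate 8. In the forward direction two aldol condensations give the cyclohexadienone 9, which is a tautomer of 10. Both prenyl groups enter as remote alkenes of an aliphatic ketone, and the ring arrives at the aromatic oxidation level by loss of water alone.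

**5 from 4, 4 from 1 and 2 by way of 3; 8 from 7, 7 from 6.** Ketone 5 comes from dimethyl 3-oxopentanedioate 1 by alkylation with 2, first at one α-carbon to give the monoprenyl diester 3 and then at the other to give 4, followed by removal of both ester groups. Dialdehyde 8 comes from ethyl 3,3-diethoxypropanoate 6 by C-formylation to 7 and hydrolysis of the acetal. Compounds 1, 2, 6 and 12 are commercial.

## Roads not taken

Alternative 1: Ring A is cut at the C4a–C5 bond and grown onto a preformed 2-aryl-4-pyranone. The precursor would be the acyl Meldrum's acid A2. On heating, A2 loses acetone and CO2 to give an acylketene. The dienol of its side chain then closes by a 6π process, with the ketene carbon (future C5) bonding to C4a, and tautomerization gives 4'-O-(methoxymethyl) Epimedonin L A1.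

- Merits: the prenyl group sits on the side-chain carbon that becomes C8, so the 8- versus 6-prenyl question is settled by construction. The 5- and 7-hydroxyls of A1 arrive free, with no protecting groups on ring A. In this respect it is better than the chosen plan, which relies on a sterically controlled allylation in step 7.
- Weak points: A2 is elaborate (a pyranone bearing a prenylated β-keto side chain). The acylketene is intercepted by any nucleophile and can dimerize. C–C bond formation at a pyranone α-carbon by this closure has thin precedent. The diprenylated ring B must still be made some other way, and A1 must finally lose its methoxymethyl group under acid, on a molecule with three ortho-prenylphenols.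
- Comparison: the chosen plan sets against it ring closures that are all carbonyl condensations, a short path to every fragment, and a solution to the ring B problem, which Alternative 1 leaves open.

Alternative 2: Ring B is bought as a cyclohexanone, ethyl 4-oxocyclohexane-1-carboxylate A4, and the two C–CH2 bonds at C3' and C5' are cut. Deprotonation of A4 with LiN(iPr)2 and alkylation with 2, twice in one flask, would give ethyl 4-oxo-3,5-diprenylcyclohexane-1-carboxylate A3, of which any diastereomer serves. Dehydrogenation of A3 would then give 10.

- Merits: this is the shortest route to 10 on paper, two or three steps against four, and A4 is a commercial ketone. Ketone-enolate alkylation has no O/C ambiguity. These advantages are conceded.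
- Weak points: the second alkylation must go to the α' carbon while proton exchange between enolate and product produces mono-, di- and geminally alkylated mixtures, and the ester α-hydrogen is a further acidic site. More serious, A3 must be raised by two oxidation levels in the presence of two electron-rich trisubstituted alkenes. Halogenation–elimination, selenoxide chemistry, quinone oxidants and Pd(OAc)2/O2 dehydrogenation all meet the prenyl alkenes or their allylic C–H bonds, and 2,6-disubstituted cyclohexanones dehydrogenate sluggishly.
- Comparison: the chosen plan has one or two steps more. In return, ring B is formed aromatic by dehydration only, so no oxidant ever meets a prenyl group, and the substitution pattern follows from the symmetry of 5, not from enolate equilibria.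

Alternative 3: Ring A is cut at three bonds (C8a–C8, C7–C6, C4a–C8a). Irradiation of the diazoketone A6 would give a vinylketene by Wolff rearrangement. Cycloaddition with the prenyl siloxyalkyne A7, four-electron ring opening and six-electron closure would give 5-(methoxymethoxy)-2-prenyl-3-(triisopropylsilyloxy)phenol A5.

- Merits: all three oxygens of ring A are differentiated by construction in A5, and the free hydroxyl is exactly the one that must become O1. The prenyl group enters on the alkyne, so C-prenylation of a phloroglucinol is avoided. In regiochemical certainty this is better than steps 6 and 7 of the chosen plan.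
- Weak points: A6 and A7 each need several steps, and the key step is photochemical. A5 still lacks the carbon on C4a, so acylation must go between the hydroxyl and the acetal oxygen and not at C6, a new regiochemical question. Two different protecting groups must come off later, one of them with acid. Ring B is not addressed at all.
- Comparison: the chosen plan reaches its ring A fragment in two steps from 12 and accepts a selectivity risk there, for which a fallback is provided. It places its one de novo ring construction on ring B, where two of the three prenyl groups and the harder alkylation problem lie.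

Key step: step 4

Remark on the chemistry: 8 is drawn as the tricarbonyl tautomer but exists as its hydroxymethylene enol and reacts in step 4 as the sodium enolate. 15 is drawn as the diketone although enol and cyclic hemiketal forms will be present. 3 is racemic and 4 is a mixture of diastereomers; their stereocentres disappear in step 2.

## Route

Step 1
Reactants: 1 dimethyl 3-oxopentanedioate; 2 prenyl bromide (1-bromo-3-methylbut-2-ene)
Product: 4 dimethyl 2,4-bis(3-methylbut-2-en-1-yl)-3-oxopentanedioate (mixture of diastereomers), via dimethyl 2-(3-methylbut-2-en-1-yl)-3-oxopentanedioate 3 (not isolated)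
Conditions: NaOMe (1.0 equiv), MeOH, 0 °C, then 2 (1.0 equiv), rt; then NaOMe (1.0 equiv) and 2 (1.0 equiv) again in the same flask, 0 °C → rt
Reagents that add atoms: prenyl bromide (second equivalent of 2), CC(C)=CCBr
Why: Sequential β-keto ester alkylation (SN2 at the primary allylic carbon), the first equivalent of 2 giving 3 and the second giving 4; in 3 the unsubstituted C4–H2 is the more acidic and less hindered site, so the second prenyl group should enter at C4 and give the 2,4-pattern, and methoxide in methanol cannot scramble the methyl esters.

Step 2
Reactants: 4 dimethyl 2,4-bis(3-methylbut-2-en-1-yl)-3-oxopentanedioate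
Product: 5 2,10-dimethylundeca-2,9-dien-6-one
Conditions: LiCl, H2O, DMSO, 150 °C
Reagents that add atoms: none
Why: Double Krapcho dealkoxycarbonylation: chloride demethylates each ester, the β-keto carboxylates lose CO2 and water protonates the enolates; the medium is neutral, so the trisubstituted alkenes are not hydrated or cyclized as they would be under acidic hydrolysis.

Step 3
Reactants: 6 ethyl 3,3-diethoxypropanoate
Product: 8 ethyl 2-formyl-3-oxopropanoate, via ethyl 2-(diethoxymethyl)-3-oxopropanoate 7 (not isolated)
Conditions: NaH, HCO2Et, THF, 0 °C → rt; then 2 M aq. HCl, rt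
Reagents that add atoms: ethyl formate, CCOC=O; water, O
Why: Crossed Claisen formylation of the ester enolate, driven by formation of the stabilized sodium enolate of 7, followed by acid hydrolysis of the diethyl acetal; the product is a stable hydroxymethylene enol that can be extracted and used directly.

Step 4
Reactants: 5 2,10-dimethylundeca-2,9-dien-6-one; 8 ethyl 2-formyl-3-oxopropanoate
Product: 10 ethyl 4-hydroxy-3,5-bis(3-methylbut-2-en-1-yl)benzoate, via ethyl 4-oxo-3,5-bis(3-methylbut-2-en-1-yl)cyclohexa-2,5-diene-1-carboxylate 9 (not isolated)
Conditions: NaOEt (2.2 equiv), EtOH, rt → 60 °C; then AcOH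
Reagents that add atoms: none
Why: NaOEt converts 8 into its sodium enolate and generates the enolate of 5 reversibly; the α-carbon C3' adds to one formyl carbon and loss of water gives the C2'=C3' bond (aldol condensation of the Knoevenagel kind). The second α-carbon C5' then attacks the remaining formyl group in a 6-(enolendo)-exo-trig aldol closure that forms C5'–C6' and ring B, and a second dehydration gives the cross-conjugated dienone 9. Removal of the C1' proton of 9, which is doubly vinylogous to the ketone and alpha to the ester, gives the phenoxide of 10, so aromatization is a proton shift and makes the sequence irreversible. The closest known reaction type is the base-mediated [3+3] condensation of 1,3-disubstituted acetones with salts of 2-substituted malonaldehydes (nitro or alkoxycarbonyl at C2) to give 2,6-disubstituted 4-substituted phenols. No stereocentre is formed. Regiochemistry cannot arise, because 5 is symmetric about its carbonyl group and 8 about C1'. The selectivity needed is cross- over self-condensation of 5; it rests on 8 having no enolizable CH2, on the higher electrophilicity of formyl carbons, and on the reversibility of ketone self-aldolization against an aromatic sink. The prenyl alkenes are isolated and inert to alkoxide, and ethoxide in ethanol cannot scramble the ethyl ester.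

Step 5
Reactants: 10 ethyl 4-hydroxy-3,5-bis(3-methylbut-2-en-1-yl)benzoate
Product: 11 ethyl 3,5-bis(3-methylbut-2-en-1-yl)-4-(prop-2-en-1-yloxy)benzoate
Conditions: allyl bromide, K2CO3, DMF, 50 °C
Reagents that add atoms: allyl bromide, C=CCBr
Why: Williamson etherification; the phenoxide flanked by two CH2 groups is still open to a primary allylic bromide, and C-allylation is blocked because both ortho positions and the para position are substituted.

Step 6
Reactants: 12 2,4,6-trihydroxyacetophenone; 2 prenyl bromide (1-bromo-3-methylbut-2-ene)
Product: 13 1-[2,4,6-trihydroxy-3-(3-methylbut-2-en-1-yl)phenyl]ethan-1-one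
Conditions: 2 (1.0 equiv), DBU, THF, 0 °C → rt
Reagents that add atoms: none
Why: C-alkylation of the ambident phloroglucinol-type phenoxide at a ring carbon; the two ring CH positions of 12 are equivalent, so mono-C-prenylation can give only one constitution, and one equivalent of bromide limits diprenylation and O-prenylation.

Step 7
Reactants: 13 1-[2,4,6-trihydroxy-3-(3-methylbut-2-en-1-yl)phenyl]ethan-1-one
Product: 14 1-[2-hydroxy-3-(3-methylbut-2-en-1-yl)-4,6-bis(prop-2-en-1-yloxy)phenyl]ethan-1-one
Conditions: allyl bromide (2.1 equiv), K2CO3, acetone, 56 °C
Reagents that add atoms: allyl bromide, C=CCBr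
Why: Williamson etherification; the 4-hydroxyl (para to the acetyl group, not chelated) should react first, then the ortho hydroxyl flanked by hydrogen in preference to the one wedged between acetyl and prenyl, and the remaining hydroxyl keeps the hydrogen bond to the carbonyl and resists K2CO3/acetone alkylation.

Step 8
Reactants: 14 1-[2-hydroxy-3-(3-methylbut-2-en-1-yl)-4,6-bis(prop-2-en-1-yloxy)phenyl]ethan-1-one; 11 ethyl 3,5-bis(3-methylbut-2-en-1-yl)-4-(prop-2-en-1-yloxy)benzoate
Product: 15 1-[2-hydroxy-3-(3-methylbut-2-en-1-yl)-4,6-bis(prop-2-en-1-yloxy)phenyl]-3-[3,5-bis(3-methylbut-2-en-1-yl)-4-(prop-2-en-1-yloxy)phenyl]propane-1,3-dione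
Conditions: LiN(SiMe3)2 (3.5 equiv), THF, −78 °C; then 11, −78 → 50 °C; AcOH quench
Reagents that add atoms: none
Why: Crossed Claisen condensation of the lithium phenoxide-enolate dianion of 14 with the non-enolizable aryl ester 11, driven by deprotonation of the product diketone by the excess base; the free hydroxyl is carried as its phenoxide and needs no protection, and allyl ethers and prenyl groups are inert to the amide base.

Step 9
Reactants: 15 1-[2-hydroxy-3-(3-methylbut-2-en-1-yl)-4,6-bis(prop-2-en-1-yloxy)phenyl]-3-[3,5-bis(3-methylbut-2-en-1-yl)-4-(prop-2-en-1-yloxy)phenyl]propane-1,3-dione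
Product: 16 2-[3,5-bis(3-methylbut-2-en-1-yl)-4-(prop-2-en-1-yloxy)phenyl]-8-(3-methylbut-2-en-1-yl)-5,7-bis(prop-2-en-1-yloxy)-4H-chromen-4-one
Conditions: conc. HCl (cat.), MeOH–THF, 40 °C
Reagents that add atoms: none
Why: Acid-catalysed cyclodehydration: the only free phenol adds to the aryl ketone carbonyl (6-exo-trig hemiketal) and water is lost through the C2 oxocarbenium ion; the other ortho oxygen is an acid-stable allyl ether, so O1 can only be the oxygen next to the prenyl group, which fixes the 8-prenyl pattern, and dilute HCl at 40 °C should not protonate the trisubstituted alkenes at a competitive rate.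

Step 10
Reactants: 16 2-[3,5-bis(3-methylbut-2-en-1-yl)-4-(prop-2-en-1-yloxy)phenyl]-8-(3-methylbut-2-en-1-yl)-5,7-bis(prop-2-en-1-yloxy)-4H-chromen-4-one
Product: 17 Epimedonin L, 5,7-dihydroxy-2-[4-hydroxy-3,5-bis(3-methylbut-2-en-1-yl)phenyl]-8-(3-methylbut-2-en-1-yl)-4H-chromen-4-one
Conditions: Pd(PPh3)4 (5 mol%), morpholine, THF, rt
Reagents that add atoms: none
Why: Tsuji–Trost deallylation: zerovalent palladium ionizes each aryl allyl ether to a π-allyl complex and a phenoxide, and morpholine captures the allyl group irreversibly; the C-prenyl groups have no leaving group and their trisubstituted alkenes do not compete, and since neither acid nor hydrogen is used, chroman formation and alkene reduction are excluded.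

## Compound list

1 | dimethyl 3-oxopentanedioate | COC(=O)CC(=O)CC(=O)OC | starting material
2 | prenyl bromide (1-bromo-3-methylbut-2-ene) | CC(C)=CCBr | starting material
3 | dimethyl 2-(3-methylbut-2-en-1-yl)-3-oxopentanedioate (racemic; formed in the flask) | COC(=O)CC(=O)C(CC=C(C)C)C(=O)OC | intermediate
4 | dimethyl 2,4-bis(3-methylbut-2-en-1-yl)-3-oxopentanedioate (mixture of diastereomers) | COC(=O)C(CC=C(C)C)C(=O)C(CC=C(C)C)C(=O)OC | intermediate
5 | 2,10-dimethylundeca-2,9-dien-6-one | CC(C)=CCCC(=O)CCC=C(C)C | intermediate
6 | ethyl 3,3-diethoxypropanoate | CCOC(=O)CC(OCC)OCC | starting material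
7 | ethyl 2-(diethoxymethyl)-3-oxopropanoate (formed as its sodium enolate; α-carbon configurationally labile) | CCOC(=O)C(C=O)C(OCC)OCC | intermediate
8 | ethyl 2-formyl-3-oxopropanoate | CCOC(=O)C(C=O)C=O | intermediate
9 | ethyl 4-oxo-3,5-bis(3-methylbut-2-en-1-yl)cyclohexa-2,5-diene-1-carboxylate | CCOC(=O)C1C=C(CC=C(C)C)C(=O)C(CC=C(C)C)=C1 | intermediate
10 | ethyl 4-hydroxy-3,5-bis(3-methylbut-2-en-1-yl)benzoate | CCOC(=O)c1cc(CC=C(C)C)c(O)c(CC=C(C)C)c1 | intermediate
11 | ethyl 3,5-bis(3-methylbut-2-en-1-yl)-4-(prop-2-en-1-yloxy)benzoate | CCOC(=O)c1cc(CC=C(C)C)c(OCC=C)c(CC=C(C)C)c1 | intermediate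
12 | 2,4,6-trihydroxyacetophenone | CC(=O)c1c(O)cc(O)cc1O | starting material
13 | 1-[2,4,6-trihydroxy-3-(3-methylbut-2-en-1-yl)phenyl]ethan-1-one | CC(=O)c1c(O)cc(O)c(CC=C(C)C)c1O | intermediate
14 | 1-[2-hydroxy-3-(3-methylbut-2-en-1-yl)-4,6-bis(prop-2-en-1-yloxy)phenyl]ethan-1-one | CC(=O)c1c(OCC=C)cc(OCC=C)c(CC=C(C)C)c1O | intermediate
15 | 1-[2-hydroxy-3-(3-methylbut-2-en-1-yl)-4,6-bis(prop-2-en-1-yloxy)phenyl]-3-[3,5-bis(3-methylbut-2-en-1-yl)-4-(prop-2-en-1-yloxy)phenyl]propane-1,3-dione | C=CCOc1cc(OCC=C)c(C(=O)CC(=O)c2cc(CC=C(C)C)c(OCC=C)c(CC=C(C)C)c2)c(O)c1CC=C(C)C | intermediate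
16 | 2-[3,5-bis(3-methylbut-2-en-1-yl)-4-(prop-2-en-1-yloxy)phenyl]-8-(3-methylbut-2-en-1-yl)-5,7-bis(prop-2-en-1-yloxy)-4H-chromen-4-one | C=CCOc1cc(OCC=C)c2c(c1CC=C(C)C)oc(-c1cc(CC=C(C)C)c(OCC=C)c(CC=C(C)C)c1)cc2=O | intermediate
17 | Epimedonin L, 5,7-dihydroxy-2-[4-hydroxy-3,5-bis(3-methylbut-2-en-1-yl)phenyl]-8-(3-methylbut-2-en-1-yl)-4H-chromen-4-one | CC(C)=CCc1cc(-c2cc(=O)c3c(O)cc(O)c(CC=C(C)C)c3o2)cc(CC=C(C)C)c1O | target

## Step count and risks

Total step count: 10. Longest linear sequence: 7 steps (steps 1, 2, 4, 5, 8, 9 and 10, from 1 to 17).

**Step 4 (key step).** Under NaOEt the dialdehyde 8 is present as a delocalized enolate, a weak electrophile. The first aldol addition may therefore be slow, and self-condensation of 5, base-induced deformylation of 8, or reversible O-cyclization of the open-chain stage to pyran-type hemiacetals could take over.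
Fallback: arene prenylation in place of ring construction. It sets out from 2 and commercial ethyl 4-hydroxybenzoate F1. The sodium phenoxide of F1 (NaH, toluene) is C-alkylated ortho to oxygen by 2, giving ethyl 4-hydroxy-3-(3-methylbut-2-en-1-yl)benzoate F2. F2 is resubmitted to the same treatment, and the route is rejoined at 10. The para position is blocked by the ester, so only the O/C and mono/di choices remain, and these are handled by the non-polar medium and by recycling F2.

**Step 7.** The second allylation may not discriminate well between the two chelating ortho hydroxyls, or may run on to the triallyl ether. The isomer with the free hydroxyl away from the prenyl group would lead to the 6-prenyl series.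
Fallback: reverse the order of events, starting from 12 and returning at 14. Bis-O-allylation of 12 (allyl bromide, K2CO3, acetone) gives 1-[2-hydroxy-4,6-bis(prop-2-en-1-yloxy)phenyl]ethan-1-one F3, whose constitution is unambiguous by symmetry. The sodium phenoxide of F3 (NaH, toluene) is then C-prenylated with 2 at the only open position ortho to the phenoxide oxygen, which gives 14. This path also bypasses the mono-C-prenylation of step 6.

**Step 8.** The electron-rich ethyl benzoate 11 may acylate the dianion of 14 too slowly, so that proton transfer and recovery of both partners dominate.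
Fallback: the Baker–Venkataraman sequence, from 11 back to 15. Saponification of 11 (LiOH, THF–MeOH–H2O, then HCl) gives 3,5-bis(3-methylbut-2-en-1-yl)-4-(prop-2-en-1-yloxy)benzoic acid F4. Esterification of F4 with the free hydroxyl of 14 (EDC·HCl, DMAP, CH2Cl2) gives 2-acetyl-6-(3-methylbut-2-en-1-yl)-3,5-bis(prop-2-en-1-yloxy)phenyl 3,5-bis(3-methylbut-2-en-1-yl)-4-(prop-2-en-1-yloxy)benzoate F5. Intramolecular acyl transfer in F5 (KOH, pyridine, 50 °C) then gives 15.

**Step 10.** The liberated ring A phenoxide is a phloroglucinol-type carbon nucleophile and may be C-allylated at C6 by the π-allyl palladium intermediate. Cleavage at the hindered 4'-oxygen may also lag.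
Fallback: isomerization and hydrolysis, which generate no allyl electrophile, from 16 to 17. Treatment of 16 with H2-activated [Ir(cod)(PMePh2)2]PF6 in THF should move only the monosubstituted allyl double bonds, giving 2-[3,5-bis(3-methylbut-2-en-1-yl)-4-[(1E)-prop-1-en-1-yloxy]phenyl]-8-(3-methylbut-2-en-1-yl)-5,7-bis[(1E)-prop-1-en-1-yloxy]-4H-chromen-4-one F6. The enol ethers of F6 are hydrolysed with dilute HCl in acetone–water at rt to give 17.

## Further compounds

F1 | step 4 | ethyl 4-hydroxybenzoate | CCOC(=O)c1ccc(O)cc1
F2 | step 4 | ethyl 4-hydroxy-3-(3-methylbut-2-en-1-yl)benzoate | CCOC(=O)c1ccc(O)c(CC=C(C)C)c1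
F3 | step 7 | 1-[2-hydroxy-4,6-bis(prop-2-en-1-yloxy)phenyl]ethan-1-one | CC(=O)c1c(O)cc(OCC=C)cc1OCC=C
F4 | step 8 | 3,5-bis(3-methylbut-2-en-1-yl)-4-(prop-2-en-1-yloxy)benzoic acid | OC(=O)c1cc(CC=C(C)C)c(OCC=C)c(CC=C(C)C)c1
F5 | step 8 | 2-acetyl-6-(3-methylbut-2-en-1-yl)-3,5-bis(prop-2-en-1-yloxy)phenyl 3,5-bis(3-methylbut-2-en-1-yl)-4-(prop-2-en-1-yloxy)benzoate | CC(=O)c1c(OCC=C)cc(OCC=C)c(CC=C(C)C)c1OC(=O)c1cc(CC=C(C)C)c(OCC=C)c(CC=C(C)C)c1
F6 | step 10 | 2-[3,5-bis(3-methylbut-2-en-1-yl)-4-[(1E)-prop-1-en-1-yloxy]phenyl]-8-(3-methylbut-2-en-1-yl)-5,7-bis[(1E)-prop-1-en-1-yloxy]-4H-chromen-4-one | C/C=C/Oc1cc(O/C=C/C)c2c(c1CC=C(C)C)oc(-c1cc(CC=C(C)C)c(O/C=C/C)c(CC=C(C)C)c1)cc2=O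
A1 | alternative 1 | 4'-O-(methoxymethyl) Epimedonin L | COCOc1c(CC=C(C)C)cc(cc1CC=C(C)C)-c1cc(=O)c2c(O)cc(O)c(CC=C(C)C)c2o1
A2 | alternative 1 | 5-{2-[6-(4-(methoxymethoxy)-3,5-bis(3-methylbut-2-en-1-yl)phenyl)-4-oxo-4H-pyran-2-yl]-5-methylhex-4-enoyl}-2,2-dimethyl-1,3-dioxane-4,6-dione (racemic) | COCOc1c(CC=C(C)C)cc(cc1CC=C(C)C)-c1cc(=O)cc(o1)C(CC=C(C)C)C(=O)C1C(=O)OC(C)(C)OC1=O
A3 | alternative 2 | ethyl 4-oxo-3,5-bis(3-methylbut-2-en-1-yl)cyclohexane-1-carboxylate (drawn all-cis) | CCOC(=O)[C@H]1C[C@@H](CC=C(C)C)C(=O)[C@@H](CC=C(C)C)C1
A4 | alternative 2 | ethyl 4-oxocyclohexane-1-carboxylate | CCOC(=O)C1CCC(=O)CC1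
A5 | alternative 3 | 5-(methoxymethoxy)-2-(3-methylbut-2-en-1-yl)-3-(triisopropylsilyloxy)phenol | COCOc1cc(O)c(CC=C(C)C)c(O[Si](C(C)C)(C(C)C)C(C)C)c1
A6 | alternative 3 | 1-diazo-3-(methoxymethoxy)but-3-en-2-one | C=C(OCOC)C(=O)C=[N+]=[N-]
A7 | alternative 3 | triisopropyl[(5-methylhex-4-en-1-yn-1-yl)oxy]silane | CC(C)=CCC#CO[Si](C(C)C)(C(C)C)C(C)C
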